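The diaryl ether is not made by joining two arenes; ring A is grown on the phenol oxygen of ring B. The feature used is that ring A (C1 bearing the quaternary side chain, C4 the hydroxyl, C5 the ether oxygen) is the dehydrogenated form of a 2-aryloxy-4-alkylcyclohex-2-enone. One amine- and base-mediated Michael–aldol annulation of aldehyde 7 with aryloxymethyl vinyl ketone 21 forms C1–C2 and C5=C6 and closes this ring; enol silylation and palladium oxidation then aromatise it. Both partners arrive with their quaternary centres in place, each set by a copper-catalysed enantioselective SN2' substitution of farnesyl phosphate, and ring B carries its catechol as MOM ethers.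

Key step: step 11

Remarks
- Atom labels: ring A as above; ring B has the ether oxygen on C1, the two hydroxyls on C2 and C3 and the side chain on C5.
- Abbreviations used in names: RQ = (3R,6E)-3,7,11-trimethyldodeca-1,6,10-trien-3-yl, SQ = its (3S,6E) mirror-image centre; ArB = 2,3-bis(methoxymethoxy)-5-(SQ)phenyl.
- Ring B is started from the free catechol aldehyde 8, taken to be a catalogue compound, so that no aryl methyl ether has to be cleaved once MOM groups and the polyene are present.
- L is a bidentate sulfonate NHC precursor of the 4,5-diphenylimidazolinium type, with N-(2-sulfonatophenyl) and N-(2,6-diethylphenyl) groups, made from 1,2-diphenylethane-1,2-diamine.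
- Assumption: steps 2 and 8 need opposite faces of C3 of 2 (alkynyl to Re, aryl to Si). Which antipode of L serves which face is to be settled on the first run; both antipodes are accessible from the (R,R)- and (S,S)-diamine.

Step 1
Reactants: 1 (2E,6E)-farnesol
Product: 2 diethyl (2E,6E)-3,7,11-trimethyldodeca-2,6,10-trien-1-yl phosphate
Conditions: (EtO)2P(O)Cl, Et3N, DMAP (cat.), CH2Cl2, 0 °C to rt
Reagents that add atoms: diethyl chlorophosphate, CCOP(=O)(Cl)OCC
Why: O-phosphorylation of the primary allylic alcohol under amine/DMAP catalysis installs the leaving group for SN2' substitution and leaves the alkenes untouched.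

Step 2
Reactants: 2 farnesyl diethyl phosphate; 3 ethynyltrimethylsilane
Product: 5 [(3R,6E)-3-ethenyl-3,7,11-trimethyldodeca-6,10-dien-1-yn-1-yl]trimethylsilane, via alkynylalane 4 (not isolated)
Conditions: 3, i-Bu2AlH, Et3N (5 mol %), hexanes, rt; then 2, CuCl2·2H2O (5 mol %), L (Re-face antipode, 5 mol %, introduced as its carbene–silver complex prepared with Ag2O), THF, −30 °C
Reagents that add atoms: none
Why: Amine-catalysed alumination of the terminal alkyne gives 4, and the chiral copper–NHC complex then transfers the alkynyl group in an enantioselective SN2' allylic substitution to the Re face of C3, which creates the vinyl group and the 3R quaternary centre under catalyst control.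

Step 3
Reactants: 5 silylated enyne
Product: 6 (3R,6E)-3-ethenyl-3,7,11-trimethyldodeca-6,10-dien-1-yne
Conditions: K2CO3 (cat.), MeOH, rt
Reagents that add atoms: none
Why: Methoxide-mediated protodesilylation of the alkynylsilane; the all-carbon quaternary centre cannot epimerise.

Step 4
Reactants: 6 terminal enyne
Product: 7 (3S,6E)-3-ethenyl-3,7,11-trimethyldodeca-6,10-dienal
Conditions: [CpRu(NCMe)3]PF6 (5 mol %), 5,5'-bis(trifluoromethyl)-2,2'-bipyridine (5 mol %), H2O, N-methylpyrrolidone, 25 °C
Reagents that add atoms: water, O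
Why: Anti-Markovnikov hydration of a terminal alkyne through a ruthenium vinylidene, whose metal-bound carbon takes up water, so only the alkyne reacts and the aldehyde forms; the descriptor changes from R to S by priority only.

Step 5
Reactants: 8 5-bromo-2,3-dihydroxybenzaldehyde
Product: 9 5-bromo-2,3-bis(methoxymethoxy)benzaldehyde
Conditions: MOMCl, i-Pr2NEt, CH2Cl2, 0 °C to reflux
Reagents that add atoms: chloromethyl methyl ether, COCCl
Why: O-alkylation of both phenols by the chloromethyl ether (Williamson-type acetal formation) gives base-stable ethers that mild acid removes at the end.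

Step 6
Reactants: 9 bis-MOM aldehyde
Product: 11 5-bromo-2,3-bis(methoxymethoxy)phenol, via aryl formate 10 (not isolated)
Conditions: mCPBA, CH2Cl2, rt; then MeOH, Et3N (cat.), rt
Reagents that add atoms: 3-chloroperoxybenzoic acid, O=C(OO)c1cccc(Cl)c1
Why: Baeyer–Villiger (Dakin-type) oxidation in which the electron-rich ortho-alkoxy aryl group migrates to give formate 10, which methanol cleaves; no alkene is present yet.

Step 7
Reactants: 11 bromophenol
Product: 12 [5-bromo-2,3-bis(methoxymethoxy)phenoxy](tert-butyl)dimethylsilane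
Conditions: TBSCl, imidazole, DMF, rt
Reagents that add atoms: tert-butyldimethylsilyl chloride, CC(C)(C)[Si](C)(C)Cl
Why: Imidazole-mediated silylation masks the acidic phenol before metalation, with a group that fluoride removes without touching the MOM ethers.

Step 8
Reactants: 12 silyl-protected aryl bromide; 2 farnesyl diethyl phosphate
Product: 15 tert-butyldimethyl[2,3-bis(methoxymethoxy)-5-(SQ)phenoxy]silane (ArB–O–TBS), via aryllithium 13 (not isolated), via arylaluminium 14 (not isolated)
Conditions: 12, t-BuLi (2 equiv), Et2O, −78 °C; Et2AlCl, −78 °C to rt; then 2, CuCl2·2H2O (5 mol %), L (Si-face antipode, 5 mol %, introduced as its carbene–silver complex prepared with Ag2O), THF, −30 °C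
Reagents that add atoms: none
Why: Bromine–lithium exchange, transmetalation to the aryl(diethyl)aluminium and copper–NHC-catalysed enantioselective SN2' allylic substitution, in which aryl transfers in preference to ethyl to the Si face of C3, set the 3S aryl-bearing quaternary centre under catalyst control.

Step 9
Reactants: 15 ArB–O–TBS; 16 2-chloro-N-methoxy-N-methylacetamide
Product: 18 2-(ArB-oxy)-N-methoxy-N-methylacetamide, via caesium phenoxide 17 (not isolated)
Conditions: CsF, DMF, rt; then 16, rt
Reagents that add atoms: none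
Why: Fluoride cleaves the aryl silyl ether and the caesium phenoxide is O-alkylated in the same flask by the α-chloro amide (Williamson ether synthesis), the MOM ethers being inert to fluoride and base.

Step 10
Reactants: 18 N-methoxy-N-methylamide; 19 vinylmagnesium bromide (CH2=CHMgBr)
Product: 21 1-(ArB-oxy)but-3-en-2-one, via magnesium chelate 20 (not isolated)
Conditions: THF, −78 to 0 °C; inverse quench into cold aqueous KHSO4; used at once
Reagents that add atoms: none
Why: Weinreb ketone synthesis, in which the five-membered magnesium chelate 20 prevents a second addition and survives until the cold acidic inverse quench, which also protonates the released N,O-dimethylhydroxylamine so that it cannot add to the enone.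

Step 11
Reactants: 7 (3S)-aldehyde (1.2 equiv); 21 aryloxymethyl vinyl ketone
Product: 24 2-(ArB-oxy)-4-(RQ)cyclohex-2-en-1-one (C4 epimers), via keto-aldehyde 22 (not isolated), via aldol adduct 23 (not isolated)
Conditions: (S)-2-[diphenyl(trimethylsilyloxy)methyl]pyrrolidine (20 mol %), ethyl 3,4-dihydroxybenzoate (20 mol %), CH2Cl2 (concentrated), 0 °C to rt; then LiOH·H2O, i-PrOH/THF, rt
Reagents that add atoms: none
Why: The secondary amine condenses with 7 to a catalytic E-enamine whose β-carbon adds to the terminal CH2 of enone 21, activated by hydrogen bonding to the catechol additive (enamine Michael addition, C1–C2), and hydrolysis releases keto-aldehyde 22 and the amine. Hydroxide then enolises the ketone toward the aryloxy-bearing methylene, the more acidic α-position and the only one that can reach the aldehyde through a six-membered transition state, and a 6-(enolendo)-exo-trig aldol addition followed by E1cB loss of water closes ring A and leaves the conjugated C5=C6 bond. The closest known reaction is the amine-catalysed Michael addition of aldehydes to vinyl ketones followed by base-mediated aldol condensation to 4-substituted cyclohex-2-enones (Robinson-type annulation), for which α'-oxygenated vinyl ketones are established acceptors. No stereocentre needs control: ring carbon C1 forms as a mixture of epimers that aromatisation erases, and the two quaternary centres carry no acidic hydrogen and pass through unchanged. The step needs chemoselectivity only, Michael addition ahead of aldehyde self-condensation and of N-alkylation of the catalyst, which the neopentyl-type aldehyde (slow self-aldol), the shielded amine and the inductively activated enone should provide.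

Step 12
Reactants: 24 cyclohexenone
Product: 26 {[6-(ArB-oxy)-4-(RQ)cyclohexa-1,5-dien-1-yl]oxy}trimethylsilane (C4 epimers), via lithium dienolate 25 (not isolated)
Conditions: LiN(i-Pr)2, THF, −78 °C; then Me3SiCl, Et3N, −78 to 0 °C; pentane, filtration, used crude
Reagents that add atoms: chlorotrimethylsilane, C[Si](C)(C)Cl
Why: Kinetic deprotonation at the α' methylene (C3 of ring A) by the hindered amide gives the cross-conjugated lithium dienolate, which the chlorosilane traps on oxygen (silyl enol ether formation).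

Step 13
Reactants: 26 silyl dienol ether
Product: 28 2-(ArB-oxy)-4-(RQ)phenol, via cyclohexadienone 27 (not isolated)
Conditions: Pd(OAc)2 (1.05 equiv), MeCN, rt
Reagents that add atoms: none
Why: Saegusa–Ito oxidation, in which the enolate passes from silicon to divalent palladium and β-hydride elimination forms C2=C3; the cyclohexa-2,5-dienone, which keeps a hydrogen on C1, enolises at once to the ring A phenol, and the uncontrolled ring stereocentre disappears.

Step 14
Reactants: 28 bis-MOM phenol
Product: 29 3-[2-hydroxy-5-(RQ)phenoxy]-5-(SQ)benzene-1,2-diol (target)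
Conditions: HCl (0.5 M in MeOH), THF, 0 °C to rt, degassed, under argon
Reagents that add atoms: none
Why: Acid-catalysed acetal exchange (methanolysis) removes both aryl MOM ethers under conditions too mild to protonate the alkenes, and no alkene is placed to cyclise onto a phenol.

Compound list
1 | (2E,6E)-farnesol | OC/C=C(\C)CC/C=C(\C)CCC=C(C)C | starting material
2 | diethyl (2E,6E)-3,7,11-trimethyldodeca-2,6,10-trien-1-yl phosphate | CCOP(=O)(OCC)OC/C=C(\C)CC/C=C(\C)CCC=C(C)C | intermediate
3 | ethynyltrimethylsilane | C#C[Si](C)(C)C | starting material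
4 | bis(2-methylpropyl)[(trimethylsilyl)ethynyl]aluminium | CC(C)C[Al](CC(C)C)C#C[Si](C)(C)C | intermediate
5 | [(3R,6E)-3-ethenyl-3,7,11-trimethyldodeca-6,10-dien-1-yn-1-yl]trimethylsilane | C=C[C@@](C)(CC/C=C(\C)CCC=C(C)C)C#C[Si](C)(C)C | intermediate
6 | (3R,6E)-3-ethenyl-3,7,11-trimethyldodeca-6,10-dien-1-yne | C=C[C@@](C)(CC/C=C(\C)CCC=C(C)C)C#C | intermediate
7 | (3S,6E)-3-ethenyl-3,7,11-trimethyldodeca-6,10-dienal | C=C[C@@](C)(CC/C=C(\C)CCC=C(C)C)CC=O | intermediate
8 | 5-bromo-2,3-dihydroxybenzaldehyde | O=Cc1cc(Br)cc(O)c1O | starting material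
9 | 5-bromo-2,3-bis(methoxymethoxy)benzaldehyde | O=Cc1cc(Br)cc(OCOC)c1OCOC | intermediate
10 | 5-bromo-2,3-bis(methoxymethoxy)phenyl formate | O=COc1cc(Br)cc(OCOC)c1OCOC | intermediate
11 | 5-bromo-2,3-bis(methoxymethoxy)phenol | Oc1cc(Br)cc(OCOC)c1OCOC | intermediate
12 | [5-bromo-2,3-bis(methoxymethoxy)phenoxy](tert-butyl)dimethylsilane | CC(C)(C)[Si](C)(C)Oc1cc(Br)cc(OCOC)c1OCOC | intermediate
13 | {3-[(tert-butyldimethylsilyl)oxy]-4,5-bis(methoxymethoxy)phenyl}lithium | [Li]c1cc(O[Si](C)(C)C(C)(C)C)c(OCOC)c(OCOC)c1 | intermediate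
14 | {3-[(tert-butyldimethylsilyl)oxy]-4,5-bis(methoxymethoxy)phenyl}diethylaluminium | CC[Al](CC)c1cc(O[Si](C)(C)C(C)(C)C)c(OCOC)c(OCOC)c1 | intermediate
15 | tert-butyldimethyl[2,3-bis(methoxymethoxy)-5-(SQ)phenoxy]silane | CC(C)(C)[Si](C)(C)Oc1cc([C@](C)(C=C)CC/C=C(\C)CCC=C(C)C)cc(OCOC)c1OCOC | intermediate
16 | 2-chloro-N-methoxy-N-methylacetamide | CON(C)C(=O)CCl | starting material
17 | caesium 2,3-bis(methoxymethoxy)-5-(SQ)phenoxide | [Cs+].[O-]c1cc([C@](C)(C=C)CC/C=C(\C)CCC=C(C)C)cc(OCOC)c1OCOC | intermediate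
18 | 2-(ArB-oxy)-N-methoxy-N-methylacetamide | CON(C)C(=O)COc1cc([C@](C)(C=C)CC/C=C(\C)CCC=C(C)C)cc(OCOC)c1OCOC | intermediate
19 | vinylmagnesium bromide | C=C[Mg]Br | starting material
20 | bromomagnesium 1-(ArB-oxy)-2-[methoxy(methyl)amino]but-3-en-2-olate | C=CC(O[Mg]Br)(N(C)OC)COc1cc([C@](C)(C=C)CC/C=C(\C)CCC=C(C)C)cc(OCOC)c1OCOC | intermediate
21 | 1-(ArB-oxy)but-3-en-2-one | C=CC(=O)COc1cc([C@](C)(C=C)CC/C=C(\C)CCC=C(C)C)cc(OCOC)c1OCOC | intermediate
22 | 6-(ArB-oxy)-5-oxo-2-(RQ)hexanal (C2 epimers) | C=C[C@@](C)(CC/C=C(\C)CCC=C(C)C)C(C=O)CCC(=O)COc1cc([C@](C)(C=C)CC/C=C(\C)CCC=C(C)C)cc(OCOC)c1OCOC | intermediate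
23 | 2-(ArB-oxy)-3-hydroxy-4-(RQ)cyclohexan-1-one (ring diastereomers) | C=C[C@@](C)(CC/C=C(\C)CCC=C(C)C)C1CCC(=O)C(Oc2cc([C@](C)(C=C)CC/C=C(\C)CCC=C(C)C)cc(OCOC)c2OCOC)C1O | intermediate
24 | 2-(ArB-oxy)-4-(RQ)cyclohex-2-en-1-one (C4 epimers) | C=C[C@@](C)(CC/C=C(\C)CCC=C(C)C)C1CCC(=O)C(Oc2cc([C@](C)(C=C)CC/C=C(\C)CCC=C(C)C)cc(OCOC)c2OCOC)=C1 | intermediate
25 | lithium 6-(ArB-oxy)-4-(RQ)cyclohexa-1,5-dien-1-olate | C=C[C@@](C)(CC/C=C(\C)CCC=C(C)C)C1CC=C(O[Li])C(Oc2cc([C@](C)(C=C)CC/C=C(\C)CCC=C(C)C)cc(OCOC)c2OCOC)=C1 | intermediate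
26 | {[6-(ArB-oxy)-4-(RQ)cyclohexa-1,5-dien-1-yl]oxy}trimethylsilane | C=C[C@@](C)(CC/C=C(\C)CCC=C(C)C)C1CC=C(O[Si](C)(C)C)C(Oc2cc([C@](C)(C=C)CC/C=C(\C)CCC=C(C)C)cc(OCOC)c2OCOC)=C1 | intermediate
27 | 2-(ArB-oxy)-4-(RQ)cyclohexa-2,5-dien-1-one | C=C[C@@](C)(CC/C=C(\C)CCC=C(C)C)C1C=CC(=O)C(Oc2cc([C@](C)(C=C)CC/C=C(\C)CCC=C(C)C)cc(OCOC)c2OCOC)=C1 | intermediate
28 | 2-(ArB-oxy)-4-(RQ)phenol | C=C[C@@](C)(CC/C=C(\C)CCC=C(C)C)c1ccc(O)c(Oc2cc([C@](C)(C=C)CC/C=C(\C)CCC=C(C)C)cc(OCOC)c2OCOC)c1 | intermediate
29 | 3-[2-hydroxy-5-(RQ)phenoxy]-5-(SQ)benzene-1,2-diol | C=C[C@@](C)(CC/C=C(\C)CCC=C(C)C)c1ccc(O)c(Oc2cc([C@](C)(C=C)CC/C=C(\C)CCC=C(C)C)cc(O)c2O)c1 | target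

Total step count: 14. Longest linear sequence: 10 steps (8 to 29 through steps 5–14); the aldehyde branch (steps 1–4) joins at step 11.

Steps most likely to fail

Step 11. Enamine formation and C–C bond formation next to the quaternary carbon may be too slow to outrun oligomerisation of 21 or conjugate addition of the amine to it. The closure may also stall at 23 or be overtaken by intermolecular aldol reactions of surplus 7. The fallback sets out from 2 and 15 and comes back at 29; it gives up the annulation and joins two finished arenes. 1-Bromo-4-(methoxymethoxy)benzene F1 is converted with t-BuLi (Et2O, −78 °C) into [4-(methoxymethoxy)phenyl]lithium F2 and with Et2AlCl into diethyl[4-(methoxymethoxy)phenyl]aluminium F3. F3 is used in the copper-catalysed SN2' substitution of 2 under the conditions of step 8, but with the mirror-image antipode of L (aryl to the Re face), to give 1-(methoxymethoxy)-4-(RQ)benzene F4. MOM-directed ortho-lithiation (n-BuLi, THF, 0 °C) gives [2-(methoxymethoxy)-5-(RQ)phenyl]lithium F5, which ICH2CH2I converts into 2-iodo-1-(methoxymethoxy)-4-(RQ)benzene F6. Phenoxide 17, generated from 15 with CsF as in step 9, is coupled with F6 in an Ullmann diaryl ether synthesis (CuI, N,N-dimethylglycine, Cs2CO3, dioxane/DMF, 90 °C). This gives 2-(ArB-oxy)-1-(methoxymethoxy)-4-(RQ)benzene F7, and the conditions of step 14 remove all three MOM groups to give 29.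

Step 8. Aryllithium 13 may equilibrate by proton transfer to a MOM-stabilised ortho-lithio isomer, and the silyl ether may migrate or be attacked. The trioxygenated, chelating aryl group may also transfer slowly, which allows ethyl transfer and erodes site and facial selectivity; a shortfall in facial selectivity would show only after step 11, as a diastereomer of 29. The fallback sets out from 2 and comes back at 18; it transfers a simpler aryl group without a silyl ether and adds the third oxygen afterwards. 4-Bromobenzene-1,2-diol F8 is protected (MOMCl, i-Pr2NEt) as 4-bromo-1,2-bis(methoxymethoxy)benzene F9. t-BuLi gives [3,4-bis(methoxymethoxy)phenyl]lithium F10 and Et2AlCl gives [3,4-bis(methoxymethoxy)phenyl]diethylaluminium F11. Substitution of 2 with the catalyst antipode of step 8 gives 1,2-bis(methoxymethoxy)-4-(SQ)benzene F12. Directed ortho-lithiation (n-BuLi, THF, 0 °C) can occur only at the position next to a MOM ether that is not flanked by the quaternary carbon, and gives [2,3-bis(methoxymethoxy)-5-(SQ)phenyl]lithium F13. B(OMe)3 converts it into dimethyl [2,3-bis(methoxymethoxy)-5-(SQ)phenyl]boronate F14, and NaOH/H2O2 oxidises this to 2,3-bis(methoxymethoxy)-5-(SQ)phenol F15. Alkylation of F15 with 16 (K2CO3, DMF) gives 18.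

Step 13. Divalent palladium may engage the six isolated C=C bonds (allylic palladation, double-bond migration), or the labile silyl dienol ether may hydrolyse back to 24 before it is oxidised. The fallback sets out from 24 and comes back at 28; it uses a metal-free, one-flask dehydrogenation of the enolate. Lithium dienolate 25 (LiN(i-Pr)2, THF, −78 °C) is treated with N-tert-butylbenzenesulfinimidoyl chloride. This gives 2-(ArB-oxy)-6-(N-tert-butyl-S-phenylsulfinimidoyl)-4-(RQ)cyclohex-2-en-1-one F16, which undergoes syn elimination at low temperature to dienone 27, and 27 tautomerises to 28.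

Further compounds
F1 | step 11 | 1-bromo-4-(methoxymethoxy)benzene | COCOc1ccc(Br)cc1
F2 | step 11 | [4-(methoxymethoxy)phenyl]lithium | [Li]c1ccc(OCOC)cc1
F3 | step 11 | diethyl[4-(methoxymethoxy)phenyl]aluminium | CC[Al](CC)c1ccc(OCOC)cc1
F4 | step 11 | 1-(methoxymethoxy)-4-(RQ)benzene | C=C[C@@](C)(CC/C=C(\C)CCC=C(C)C)c1ccc(OCOC)cc1
F5 | step 11 | [2-(methoxymethoxy)-5-(RQ)phenyl]lithium | C=C[C@@](C)(CC/C=C(\C)CCC=C(C)C)c1ccc(OCOC)c([Li])c1
F6 | step 11 | 2-iodo-1-(methoxymethoxy)-4-(RQ)benzene | C=C[C@@](C)(CC/C=C(\C)CCC=C(C)C)c1ccc(OCOC)c(I)c1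
F7 | step 11 | 2-(ArB-oxy)-1-(methoxymethoxy)-4-(RQ)benzene | C=C[C@@](C)(CC/C=C(\C)CCC=C(C)C)c1ccc(OCOC)c(Oc2cc([C@](C)(C=C)CC/C=C(\C)CCC=C(C)C)cc(OCOC)c2OCOC)c1
F8 | step 8 | 4-bromobenzene-1,2-diol | Oc1ccc(Br)cc1O
F9 | step 8 | 4-bromo-1,2-bis(methoxymethoxy)benzene | COCOc1ccc(Br)cc1OCOC
F10 | step 8 | [3,4-bis(methoxymethoxy)phenyl]lithium | [Li]c1ccc(OCOC)c(OCOC)c1
F11 | step 8 | [3,4-bis(methoxymethoxy)phenyl]diethylaluminium | CC[Al](CC)c1ccc(OCOC)c(OCOC)c1
F12 | step 8 | 1,2-bis(methoxymethoxy)-4-(SQ)benzene | C=C[C@](C)(CC/C=C(\C)CCC=C(C)C)c1ccc(OCOC)c(OCOC)c1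
F13 | step 8 | [2,3-bis(methoxymethoxy)-5-(SQ)phenyl]lithium | [Li]c1cc([C@](C)(C=C)CC/C=C(\C)CCC=C(C)C)cc(OCOC)c1OCOC
F14 | step 8 | dimethyl [2,3-bis(methoxymethoxy)-5-(SQ)phenyl]boronate | COB(OC)c1cc([C@](C)(C=C)CC/C=C(\C)CCC=C(C)C)cc(OCOC)c1OCOC
F15 | step 8 | 2,3-bis(methoxymethoxy)-5-(SQ)phenol | Oc1cc([C@](C)(C=C)CC/C=C(\C)CCC=C(C)C)cc(OCOC)c1OCOC
F16 | step 13 | 2-(ArB-oxy)-6-(N-tert-butyl-S-phenylsulfinimidoyl)-4-(RQ)cyclohex-2-en-1-one | C=C[C@@](C)(CC/C=C(\C)CCC=C(C)C)C1CC(S(=NC(C)(C)C)c2ccccc2)C(=O)C(Oc2cc([C@](C)(C=C)CC/C=C(\C)CCC=C(C)C)cc(OCOC)c2OCOC)=C1
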